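The 2(5H)-furanone is closed at its C4–C5 bond. C4, the ring's vinylic carbon β to the lactone carbonyl, is a latent β-keto ester carbon (used as its Z-enol triflate). C5, the O-bound methylene, is brought in as a stannylmethyl ester, so the ring's own O1–C2(=O) ester is the tether. One intramolecular Stille coupling thus converts an acyclic trienyl 3-(triflyloxy)enoate (tributylstannyl)methyl ester, built from farnesyl acetate via a dioxinone, into the 4-dienylbutenolide. The terminal epoxide then unmasks an aldehyde, which a Z-selective Horner–Wadsworth–Emmons reaction joins to the (R)-phosphono lactone from (R)-5-(hydroxymethyl)butyrolactone.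

Key step: step 8

Assumption: (tributylstannyl)methanol, bis(2,2,2-trifluoroethyl) phosphorochloridate and (R)-5-(hydroxymethyl)oxolan-2-one are taken as purchasable; the epoxide centre made in steps 1–2 is racemic and is excised in step 9.

Step 1
Reactants: 1 (2E,6E)-farnesyl acetate
Product: 2 (2E,6E)-10-bromo-11-hydroxy-3,7,11-trimethyldodeca-2,6-dien-1-yl acetate (racemic)
Conditions: NBS (1.05 equiv), THF/H2O 3:1, 0 °C
Reagents that add atoms: N-bromosuccinimide O=C1CCC(=O)N1Br; water O
Why: Bromohydrin formation, in which NBS in aqueous THF attacks the exposed, electron-rich terminal trisubstituted alkene in preference to the internal and the acetate-deactivated ones and water opens the bromonium ion at the tertiary carbon; the new C–Br centre is racemic and is removed in step 9.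

Step 2
Reactants: 2 (2E,6E)-10-bromo-11-hydroxy-3,7,11-trimethyldodeca-2,6-dien-1-yl acetate
Product: 3 (2E,6E)-9-(3,3-dimethyloxiran-2-yl)-3,7-dimethylnona-2,6-dien-1-ol (racemic)
Conditions: K2CO3 (2.5 equiv), MeOH, rt
Reagents that add atoms: none
Why: Intramolecular Williamson etherification of the bromohydrin closes the epoxide (still racemic) while carbonate in methanol transesterifies the acetate off.

Step 3
Reactants: 3 (2E,6E)-9-(3,3-dimethyloxiran-2-yl)-3,7-dimethylnona-2,6-dien-1-ol
Product: 4 (2E,6E)-9-(3,3-dimethyloxiran-2-yl)-3,7-dimethylnona-2,6-dienal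
Conditions: activated MnO2 (excess), CH2Cl2, rt
Reagents that add atoms: none
Why: Manganese dioxide oxidation is selective for the allylic alcohol, keeps the 2E geometry and leaves the epoxide alone.

Step 4
Reactants: 5 2,2,6-trimethyl-4H-1,3-dioxin-4-one
Product: 6 diethyl [(2,2-dimethyl-4-oxo-4H-1,3-dioxin-6-yl)methyl]phosphonate
Conditions: LDA (2.1 equiv), THF, −78 °C; then ClP(O)(OEt)2, −78 → 0 °C
Reagents that add atoms: diethyl chlorophosphate CCOP(=O)(Cl)OCC
Why: The lithium dienolate of the dioxinone is phosphorylated at its exocyclic γ-carbon (enolate phosphorylation), the established way to this vinylogous Horner–Wadsworth–Emmons reagent.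

Step 5
Reactants: 4 (2E,6E)-9-(3,3-dimethyloxiran-2-yl)-3,7-dimethylnona-2,6-dienal; 6 diethyl [(2,2-dimethyl-4-oxo-4H-1,3-dioxin-6-yl)methyl]phosphonate
Product: 7 6-[(1E,3E,7E)-10-(3,3-dimethyloxiran-2-yl)-4,8-dimethyldeca-1,3,7-trien-1-yl]-2,2-dimethyl-4H-1,3-dioxin-4-one
Conditions: 6, NaH, THF, 0 °C; then 4, 0 °C → rt
Reagents that add atoms: none
Why: Horner–Wadsworth–Emmons olefination of the enal with the stabilised vinylogous phosphonate should give the new disubstituted alkene as the E isomer under thermodynamic control.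

Step 6
Reactants: 7 6-[(1E,3E,7E)-10-(3,3-dimethyloxiran-2-yl)-4,8-dimethyldeca-1,3,7-trien-1-yl]-2,2-dimethyl-4H-1,3-dioxin-4-one; 8 (tributylstannyl)methanol
Product: 10 (tributylstannyl)methyl (4E,6E,10E)-13-(3,3-dimethyloxiran-2-yl)-7,11-dimethyl-3-oxotrideca-4,6,10-trienoate, via acylketene 9 (not isolated)
Conditions: 8 (1.1 equiv), toluene, 110 °C
Reagents that add atoms: none
Why: Thermal retro-[4+2] of the dioxinone expels acetone and the acylketene is trapped by the primary alcohol (acylketene acylation), which gives the β-keto ester under neutral conditions that spare the epoxide and the C–Sn bond.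

Step 7
Reactants: 10 (tributylstannyl)methyl (4E,6E,10E)-13-(3,3-dimethyloxiran-2-yl)-7,11-dimethyl-3-oxotrideca-4,6,10-trienoate
Product: 11 (tributylstannyl)methyl (2Z,4E,6E,10E)-13-(3,3-dimethyloxiran-2-yl)-7,11-dimethyl-3-{[(trifluoromethyl)sulfonyl]oxy}trideca-2,4,6,10-tetraenoate
Conditions: NaH (1.1 equiv), THF, 0 °C; then PhNTf2 (1.1 equiv), 0 °C → rt
Reagents that add atoms: N-phenyl-bis(trifluoromethanesulfonimide) O=S(=O)(N(c1ccccc1)S(=O)(=O)C(F)(F)F)C(F)(F)F
Why: Enol triflate formation, in which the sodium enolate of the β-keto ester is chelated between both carbonyl oxygens and is O-sulfonylated in that geometry, so the triflate should end up cis to the ester (2Z).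

Step 8
Reactants: 11 (tributylstannyl)methyl (2Z,4E,6E,10E)-13-(3,3-dimethyloxiran-2-yl)-7,11-dimethyl-3-{[(trifluoromethyl)sulfonyl]oxy}trideca-2,4,6,10-tetraenoate
Product: 12 4-[(1E,3E,7E)-10-(3,3-dimethyloxiran-2-yl)-4,8-dimethyldeca-1,3,7-trien-1-yl]furan-2(5H)-one
Conditions: Pd2(dba)3 (5 mol %), AsPh3 (20 mol %), CuI (20 mol %), LiCl (3 equiv), NMP, 50 °C, 2 mM (slow addition of 11)
Reagents that add atoms: none
Why: Pd(0) inserts into the vinylic C–OTf bond with retention, placing palladium on the former ketone carbon (ring C4) cis to the ester; the ester-tethered CH2 group (ring C5) is then handed from tin to palladium, with Cu(I) and chloride assisting, to give a six-membered oxa-palladacycle, and C(sp2)–C(sp3) reductive elimination contracts it to the lactone. The closest known reaction type is the Migita–Kosugi–Stille coupling of α-oxygenated methylstannanes (hydroxymethyl- and acyloxymethyl-stannanes) with alkenyl triflates, here run intramolecularly. The single ring closed is the five-membered lactone, formed at a vinylic carbon whose double bond stays inside the ring (formally a 5-endo closure), which the metallacycle route makes geometrically feasible. No stereocentre is created; the ring alkene is necessarily cis and sits where the (Z)-triflate put it, and the 1E,3E-diene is not involved. The step needs transfer of the oxymethyl group rather than butyl and cyclisation rather than oligomerisation: the α-oxygen and carbonyl coordination to tin activate the Sn–CH2O bond, the Z geometry keeps palladium next to the tether, and high dilution disfavours intermolecular coupling. The non-allylic epoxide and the isolated trisubstituted alkenes offer Pd(0) no reactive site.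

Step 9
Reactants: 12 4-[(1E,3E,7E)-10-(3,3-dimethyloxiran-2-yl)-4,8-dimethyldeca-1,3,7-trien-1-yl]furan-2(5H)-one
Product: 14 (4E,8E,10E)-4,8-dimethyl-11-(5-oxo-2,5-dihydrofuran-3-yl)undeca-4,8,10-trienal, via glycol 13 (not isolated)
Conditions: H5IO6 (1.3 equiv), THF/H2O, 0 °C
Reagents that add atoms: none
Why: Periodic acid hydrolyses the trisubstituted epoxide to the glycol and cleaves it (Malaprade cleavage) to the aldehyde and acetone, which removes the racemic centre without oxidising the butenolide or the alkenes.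

Step 10
Reactants: 15 (5R)-5-(hydroxymethyl)oxolan-2-one
Product: 16 (2R)-5-oxooxolane-2-carbaldehyde
Conditions: Dess–Martin periodinane (1.2 equiv), CH2Cl2, 0 °C → rt; used crude
Reagents that add atoms: none
Why: Dess–Martin oxidation of the primary alcohol under non-basic conditions should give the α-oxygenated aldehyde without touching the stereocentre, which comes from the chiral pool.

Step 11
Reactants: 16 (2R)-5-oxooxolane-2-carbaldehyde
Product: 17 (5R)-5-(2-methylprop-1-en-1-yl)oxolan-2-one
Conditions: i-PrPPh3I (1.3 equiv), KHMDS (1.25 equiv), THF, 0 °C; then 16, −78 → 0 °C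
Reagents that add atoms: isopropyltriphenylphosphonium iodide CC(C)[P+](c1ccccc1)(c1ccccc1)c1ccccc1.[I-]
Why: Wittig olefination with the non-stabilised isopropylidene ylide at low temperature should convert the aldehyde to the trisubstituted alkene faster than the ylide enolises it or attacks the lactone, so the (R) centre is retained.

Step 12
Reactants: 17 (5R)-5-(2-methylprop-1-en-1-yl)oxolan-2-one
Product: 19 bis(2,2,2-trifluoroethyl) [(5R)-5-(2-methylprop-1-en-1-yl)-2-oxooxolan-3-yl]phosphonate, via enol phosphate 18 (not isolated)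
Conditions: LDA (2.3 equiv), THF, −78 °C; then ClP(O)(OCH2CF3)2 (1.1 equiv), −78 °C → rt; AcOH quench
Reagents that add atoms: bis(2,2,2-trifluoroethyl) phosphorochloridate O=P(Cl)(OCC(F)(F)F)OCC(F)(F)F
Why: The lithium lactone enolate is O-phosphorylated and the ketene acetal phosphate undergoes the base-induced 1,3-phosphoryl shift (vinyl phosphate to phosphonate rearrangement) to the stabilised α-phosphono lactone anion; the γ-centre is not involved and the new α-centre (both epimers) is lost in step 13.

Step 13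
Reactants: 14 (4E,8E,10E)-4,8-dimethyl-11-(5-oxo-2,5-dihydrofuran-3-yl)undeca-4,8,10-trienal; 19 bis(2,2,2-trifluoroethyl) [(5R)-5-(2-methylprop-1-en-1-yl)-2-oxooxolan-3-yl]phosphonate
Product: 20 (3Z,5R)-3-[(4E,8E,10E)-4,8-dimethyl-11-(5-oxo-2,5-dihydrofuran-3-yl)undeca-4,8,10-trien-1-ylidene]-5-(2-methylprop-1-en-1-yl)oxolan-2-one
Conditions: 19 (1.2 equiv), KHMDS (1.15 equiv), 18-crown-6 (3 equiv), THF, −78 °C; then 14, −78 °C, cold quench
Reagents that add atoms: none
Why: Still–Gennari-type Horner–Wadsworth–Emmons olefination, in which the electron-poor bis(trifluoroethyl) phosphonate with a dissociated potassium counter-ion adds irreversibly and eliminates fast, so kinetic control should place the aldehyde chain cis to the lactone carbonyl (3Z); the (R) centre is carried through unchanged and the weakly basic phosphonate anion does not deprotonate the butenolide.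

Compound list
1 | (2E,6E)-3,7,11-trimethyldodeca-2,6,10-trien-1-yl acetate ((2E,6E)-farnesyl acetate) | CC(C)=CCC/C(C)=C/CC/C(C)=C/COC(C)=O | starting material
2 | (2E,6E)-10-bromo-11-hydroxy-3,7,11-trimethyldodeca-2,6-dien-1-yl acetate (racemic) | CC(C)(O)C(Br)CC/C(C)=C/CC/C(C)=C/COC(C)=O | intermediate
3 | (2E,6E)-9-(3,3-dimethyloxiran-2-yl)-3,7-dimethylnona-2,6-dien-1-ol (racemic) | CC1(C)OC1CC/C(C)=C/CC/C(C)=C/CO | intermediate
4 | (2E,6E)-9-(3,3-dimethyloxiran-2-yl)-3,7-dimethylnona-2,6-dienal (racemic) | CC1(C)OC1CC/C(C)=C/CC/C(C)=C/C=O | intermediate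
5 | 2,2,6-trimethyl-4H-1,3-dioxin-4-one | CC1=CC(=O)OC(C)(C)O1 | starting material
6 | diethyl [(2,2-dimethyl-4-oxo-4H-1,3-dioxin-6-yl)methyl]phosphonate | CCOP(=O)(CC1=CC(=O)OC(C)(C)O1)OCC | intermediate
7 | 6-[(1E,3E,7E)-10-(3,3-dimethyloxiran-2-yl)-4,8-dimethyldeca-1,3,7-trien-1-yl]-2,2-dimethyl-4H-1,3-dioxin-4-one | CC1(C)OC1CC/C(C)=C/CC/C(C)=C/C=C/C1=CC(=O)OC(C)(C)O1 | intermediate
8 | (tributylstannyl)methanol | CCCC[Sn](CO)(CCCC)CCCC | starting material
9 | (4E,6E,10E)-13-(3,3-dimethyloxiran-2-yl)-7,11-dimethyltrideca-1,4,6,10-tetraene-1,3-dione (acylketene) | CC1(C)OC1CC/C(C)=C/CC/C(C)=C/C=C/C(=O)C=C=O | intermediate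
10 | (tributylstannyl)methyl (4E,6E,10E)-13-(3,3-dimethyloxiran-2-yl)-7,11-dimethyl-3-oxotrideca-4,6,10-trienoate | CC1(C)OC1CC/C(C)=C/CC/C(C)=C/C=C/C(=O)CC(=O)OC[Sn](CCCC)(CCCC)CCCC | intermediate
11 | (tributylstannyl)methyl (2Z,4E,6E,10E)-13-(3,3-dimethyloxiran-2-yl)-7,11-dimethyl-3-{[(trifluoromethyl)sulfonyl]oxy}trideca-2,4,6,10-tetraenoate | CC1(C)OC1CC/C(C)=C/CC/C(C)=C/C=C/C(OS(=O)(=O)C(F)(F)F)=C/C(=O)OC[Sn](CCCC)(CCCC)CCCC | intermediate
12 | 4-[(1E,3E,7E)-10-(3,3-dimethyloxiran-2-yl)-4,8-dimethyldeca-1,3,7-trien-1-yl]furan-2(5H)-one | CC1(C)OC1CC/C(C)=C/CC/C(C)=C/C=C/C1=CC(=O)OC1 | intermediate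
13 | 4-[(1E,3E,7E)-11,12-dihydroxy-4,8,12-trimethyltrideca-1,3,7-trien-1-yl]furan-2(5H)-one (glycol) | CC(C)(O)C(O)CC/C(C)=C/CC/C(C)=C/C=C/C1=CC(=O)OC1 | intermediate
14 | (4E,8E,10E)-4,8-dimethyl-11-(5-oxo-2,5-dihydrofuran-3-yl)undeca-4,8,10-trienal | O=CCC/C(C)=C/CC/C(C)=C/C=C/C1=CC(=O)OC1 | intermediate
15 | (5R)-5-(hydroxymethyl)oxolan-2-one | OC[C@H]1CCC(=O)O1 | starting material
16 | (2R)-5-oxooxolane-2-carbaldehyde | O=C[C@H]1CCC(=O)O1 | intermediate
17 | (5R)-5-(2-methylprop-1-en-1-yl)oxolan-2-one | CC(C)=C[C@H]1CCC(=O)O1 | intermediate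
18 | bis(2,2,2-trifluoroethyl) (5R)-5-(2-methylprop-1-en-1-yl)-4,5-dihydrofuran-2-yl phosphate (enol phosphate) | CC(C)=C[C@H]1CC=C(OP(=O)(OCC(F)(F)F)OCC(F)(F)F)O1 | intermediate
19 | bis(2,2,2-trifluoroethyl) [(5R)-5-(2-methylprop-1-en-1-yl)-2-oxooxolan-3-yl]phosphonate (both C3 epimers) | CC(C)=C[C@H]1CC(C(=O)O1)P(=O)(OCC(F)(F)F)OCC(F)(F)F | intermediate
20 | (3Z,5R)-3-[(4E,8E,10E)-4,8-dimethyl-11-(5-oxo-2,5-dihydrofuran-3-yl)undeca-4,8,10-trien-1-ylidene]-5-(2-methylprop-1-en-1-yl)oxolan-2-one | CC(C)=C[C@H]1C/C(=C/CC/C(C)=C/CC/C(C)=C/C=C/C2=CC(=O)OC2)C(=O)O1 | target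

Total step count: 13.
Longest linear sequence: 9 steps (steps 1, 2, 3, 5, 6, 7, 8, 9, 13, from farnesyl acetate).

Steps most likely to fail

Step 8. The tin-to-palladium transfer within one molecule may be slow, because the ester tether has to rotate out of its preferred Z conformation (O–CH2 syn to C=O) before the stannylmethyl group can reach the vinylic carbon. Intermolecular coupling to oligomers, butyl transfer and protodestannylation may then compete. The fallback makes the same carbon–carbon bond without the tether and lets the ring close through the oxygen. It sets out from dioxinone 7: thermolysis in toluene with methanol gives methyl (4E,6E,10E)-13-(3,3-dimethyloxiran-2-yl)-7,11-dimethyl-3-oxotrideca-4,6,10-trienoate F1; NaH and PhNTf2 give its (Z)-enol triflate F2; intermolecular Stille coupling of F2 with stannane 8 (Pd(PPh3)4, LiCl, dioxane, 80 °C) gives the γ-hydroxy (Z)-enoate F3, whose hydroxymethyl group is cis to the ester and should lactonise in the flask, or with a trace of PPTS, to butenolide 12, where the route is rejoined.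

Step 13. Kinetic control may be incomplete with the cyclic phosphonate, so that the E-alkylidene lactone forms beside the Z isomer. The fallback builds the alkene with an acyclic Still–Gennari reagent and sets the carbinol centre afterwards by reagent control. It sets out from aldehyde 14: chloroacetyl chloride and 2-methylpropene (AlCl3, then loss of HCl) give 1-chloro-4-methylpent-3-en-2-one F4; F4 alkylates the sodium salt of commercial methyl bis(2,2,2-trifluoroethyl)phosphonoacetate (NaH, cat. NaI, THF) to the γ-keto phosphonate F5; olefination of 14 with F5 (KHMDS, 18-crown-6, THF, −78 °C) should give the (Z)-enoate enone F6; Corey–Bakshi–Shibata reduction with the (S)-oxazaborolidine and catecholborane should reduce only the enone carbonyl, to the (R)-allylic alcohol F7, which lactonises with PPTS to target 20.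

Step 12. The amide base may attack phosphorus and expel trifluoroethoxide, or the phosphoryl shift may stall at the enol phosphate. The fallback forms the P–C bond by carbene insertion. It sets out from lactone 17: LiHMDS and 2,2,2-trifluoroethyl trifluoroacetate give the α-trifluoroacetyl lactone F8, which is treated directly with methanesulfonyl azide and Et3N (detrifluoroacetylative diazo transfer) to give the α-diazo lactone F9; Rh2(OAc)4-catalysed P–H insertion with bis(2,2,2-trifluoroethyl) phosphite (toluene, 60 °C) then gives phosphono lactone 19, where the route is rejoined.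

Further compounds
F1 | step 8 | methyl (4E,6E,10E)-13-(3,3-dimethyloxiran-2-yl)-7,11-dimethyl-3-oxotrideca-4,6,10-trienoate | CC1(C)OC1CC/C(C)=C/CC/C(C)=C/C=C/C(=O)CC(=O)OC
F2 | step 8 | methyl (2Z,4E,6E,10E)-13-(3,3-dimethyloxiran-2-yl)-7,11-dimethyl-3-{[(trifluoromethyl)sulfonyl]oxy}trideca-2,4,6,10-tetraenoate | CC1(C)OC1CC/C(C)=C/CC/C(C)=C/C=C/C(OS(=O)(=O)C(F)(F)F)=C/C(=O)OC
F3 | step 8 | methyl (2Z,4E,6E,10E)-13-(3,3-dimethyloxiran-2-yl)-3-(hydroxymethyl)-7,11-dimethyltrideca-2,4,6,10-tetraenoate | CC1(C)OC1CC/C(C)=C/CC/C(C)=C/C=C/C(CO)=C/C(=O)OC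
F4 | step 13 | 1-chloro-4-methylpent-3-en-2-one | CC(C)=CC(=O)CCl
F5 | step 13 | methyl 2-[bis(2,2,2-trifluoroethoxy)phosphoryl]-6-methyl-4-oxohept-5-enoate | COC(=O)C(CC(=O)C=C(C)C)P(=O)(OCC(F)(F)F)OCC(F)(F)F
F6 | step 13 | methyl (2Z,6E,10E,12E)-6,10-dimethyl-2-(4-methyl-2-oxopent-3-en-1-yl)-13-(5-oxo-2,5-dihydrofuran-3-yl)trideca-2,6,10,12-tetraenoate | COC(=O)/C(CC(=O)C=C(C)C)=C\CC/C(C)=C/CC/C(C)=C/C=C/C1=CC(=O)OC1
F7 | step 13 | methyl (2Z,6E,10E,12E)-2-[(2R)-2-hydroxy-4-methylpent-3-en-1-yl]-6,10-dimethyl-13-(5-oxo-2,5-dihydrofuran-3-yl)trideca-2,6,10,12-tetraenoate | COC(=O)/C(C[C@@H](O)C=C(C)C)=C\CC/C(C)=C/CC/C(C)=C/C=C/C1=CC(=O)OC1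
F8 | step 12 | (5R)-5-(2-methylprop-1-en-1-yl)-3-(trifluoroacetyl)oxolan-2-one | CC(C)=C[C@H]1CC(C(=O)C(F)(F)F)C(=O)O1
F9 | step 12 | (5R)-3-diazo-5-(2-methylprop-1-en-1-yl)oxolan-2-one | CC(C)=C[C@H]1CC(=[N+]=[N-])C(=O)O1
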